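**Retrosynthetic overview**

1. Target 14 (ring A = quinone ring, ring B = benzenoid ring of the naphthalene, ring C = trimethoxyphenyl; naphthoquinone numbering) is opened in ring A at C3–C4 and C4–C4a. C4 goes back to carbon monoxide and C4a to an aryl bromide, which leaves aryl 1-methoxyvinyl ketone 13.
2. Enabling feature: C3 is the unsubstituted =CH terminus of the vinylogous ester C1(=O)–C2(OMe)=C3, C1 sits on C8a, and C4 is a carbonyl on the neighbouring ring B carbon C4a. An aroylpalladium generated at C4a therefore meets the C2=C3 alkene in a six-membered endo array, and β-hydride elimination at C3 gives the quinone level directly.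
3. 13 comes from ketal 12 by loss of methanol. Ring B of 12 is made by a Diels–Alder reaction of aryl diene 5 with bromo ynone 10 followed by dehydrogenation; this sets the contiguous aryl/acyl/bromine pattern and so determines which carbonyl ends up next to the methoxy carbon.
4. 5 comes from 2,4,5-trimethoxybenzaldehyde 1 by Horner–Wadsworth–Emmons and Wittig olefinations; 10 comes from methyl 2,2-dimethoxypropanoate 7 and ethynyltrimethylsilane 6.
5. Ring order: ring C is purchased, ring B is formed by cycloaddition/aromatisation (step 5), ring A is closed last by carbonylative cyclisation (step 7).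

Key step: step 7

Assumption: the target has no stereocentre and its biaryl axis is drawn without configuration, so 14 is made without control of the axis (racemic if rotation proves slow).

**Route**

Step 1
Reactants: 1 2,4,5-trimethoxybenzaldehyde; 2 diethyl (3-oxobutan-2-yl)phosphonate
Product: 4 (E)-3-methyl-4-(2,4,5-trimethoxyphenyl)but-3-en-2-one, via sodium phosphonate carbanion 3 (not isolated)
Conditions: 2, NaH, THF, 0 °C; then 1, 0 → 65 °C
Reagents that add atoms: none
Why: Horner–Wadsworth–Emmons olefination of an aromatic aldehyde with an α-methyl β-ketophosphonate should give the trisubstituted enone with the thermodynamically preferred E geometry (aryl trans to acetyl), the methyl branch being carried in by the phosphonate.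

Step 2
Reactants: 4 (E)-3-methyl-4-(2,4,5-trimethoxyphenyl)but-3-en-2-one
Product: 5 (E)-1-(2,3-dimethylbuta-1,3-dien-1-yl)-2,4,5-trimethoxybenzene
Conditions: Ph3PCH3Br, KOt-Bu, THF, 0 °C → rt
Reagents that add atoms: methyltriphenylphosphonium bromide, C[P+](c1ccccc1)(c1ccccc1)c1ccccc1.[Br-]
Why: Wittig methylenation of the methyl ketone with the non-stabilised ylide should convert C=O into the 1,1-disubstituted alkene without touching the E trisubstituted alkene, giving a diene whose aryl group is on the outside of the s-cis conformer.

Step 3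
Reactants: 6 ethynyltrimethylsilane; 7 methyl 2,2-dimethoxypropanoate
Product: 9 4,4-dimethoxy-1-(trimethylsilyl)pent-1-yn-3-one, via lithium trimethylsilylacetylide 8 (not isolated)
Conditions: 6, n-BuLi, THF, −78 °C; then 7, −78 °C; sat. NH4Cl at −78 °C
Reagents that add atoms: none
Why: Acylation of a lithium acetylide by an ester should stop at the ynone because the α,α-dimethoxy groups chelate lithium and hold the tetrahedral adduct until the cold quench, as is known for dialkoxyacetate esters.

Step 4
Reactants: 9 4,4-dimethoxy-1-(trimethylsilyl)pent-1-yn-3-one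
Product: 10 1-bromo-4,4-dimethoxypent-1-yn-3-one
Conditions: NBS, AgNO3 (10 mol %), acetone, rt, dark
Reagents that add atoms: N-bromosuccinimide, O=C1CCC(=O)N1Br
Why: Silver-catalysed desilylative bromination of a silylalkyne (silver acetylide formation, then bromination by NBS) is a standard route to 1-bromoalkynes and should tolerate the ynone and the ketal.

Step 5
Reactants: 5 (E)-1-(2,3-dimethylbuta-1,3-dien-1-yl)-2,4,5-trimethoxybenzene; 10 1-bromo-4,4-dimethoxypent-1-yn-3-one
Product: 12 1-[3-bromo-2',4',5'-trimethoxy-5,6-dimethyl-(1,1'-biphenyl)-2-yl]-2,2-dimethoxypropan-1-one, via bromocyclohexadiene adduct 11 (not isolated)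
Conditions: toluene, 70 °C; then DDQ (1.1 equiv), rt
Reagents that add atoms: none
Why: In this normal-demand Diels–Alder reaction the larger HOMO coefficient at the unsubstituted CH2 terminus of the 1-aryl diene should pair with the bromine-bearing β-carbon of the ynone, so the acyl-bearing carbon bonds to the aryl-bearing terminus ("ortho" orientation), and DDQ dehydrogenation of the 1,4-cyclohexadiene is driven by aromatisation and removes the single racemic stereocentre of 11.

Step 6
Reactants: 12 1-[3-bromo-2',4',5'-trimethoxy-5,6-dimethyl-(1,1'-biphenyl)-2-yl]-2,2-dimethoxypropan-1-one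
Product: 13 1-[3-bromo-2',4',5'-trimethoxy-5,6-dimethyl-(1,1'-biphenyl)-2-yl]-2-methoxyprop-2-en-1-one
Conditions: TMSOTf, i-Pr2NEt, CH2Cl2, 0 °C → rt; NaHCO3 work-up
Reagents that add atoms: none
Why: Lewis-acid-mediated elimination of methanol from a dimethyl ketal (TMSOTf ionises one methoxy group, the amine deprotonates the adjacent methyl, the only C–H position available) is a standard ketal-to-enol-ether conversion, precedented for α-keto ketals such as pyruvate and butanedione ketals, and should leave the non-enolisable aryl ketone, the aryl bromide and the aryl methyl ethers untouched.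

Step 7
Reactants: 13 1-[3-bromo-2',4',5'-trimethoxy-5,6-dimethyl-(1,1'-biphenyl)-2-yl]-2-methoxyprop-2-en-1-one
Product: 14 2-methoxy-6,7-dimethyl-8-(2,4,5-trimethoxyphenyl)naphthalene-1,4-dione
Conditions: PdCl2(PPh3)2 (5 mol %), CO (40 atm), Et3N (2 equiv), MeCN/toluene 1:1, 100 °C
Reagents that add atoms: carbon monoxide, [C-]#[O+]
Why: Zerovalent palladium (formed in situ from PdCl2(PPh3)2, CO and Et3N) should add oxidatively to the C–Br bond, CO inserts to give the aroylpalladium bromide on the ring B carbon ortho to the enone, and the acyl group then adds across the tethered C=CH2 with acyl to the unsubstituted terminus and palladium to the methoxy-bearing carbon, where it is held as a palladium enolate of the original ketone; syn β-hydride elimination of one of the two hydrogens of the new C3 methylene restores the C=C bond and Et3N regenerates zerovalent palladium, so the quinone oxidation level and the vinylogous ester arise directly. The closest known reaction type is the cyclic acylpalladation (carbonylative Heck cyclisation) of 2-haloaryl vinyl ketones, α-substituted ones included, which gives 1,4-naphthoquinones in the endo mode. Ring A is closed by a 6-endo-trig acylpalladation, CO acting as the one-carbon partner of a formal [5+1] annulation that forms two C–C bonds. No stereocentre is created. The step needs endo over exo insertion and must keep the methoxy carbon next to the carbonyl that is already present in 13: the enone polarisation and the lower substitution of the CH2 terminus direct the acyl carbon there, the exo alternative would build a quaternary centre carrying an alkylpalladium without β-hydrogen, and the position of the methoxy group relative to ring C is already set in 12 by the orientation of the Diels–Alder reaction of step 5. Direct Heck cyclisation without CO is geometrically excluded (four-membered or 5-endo closure), and the aryl methyl ethers and the hindered biaryl are inert under these conditions.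

**Compound list**

1 | 2,4,5-trimethoxybenzaldehyde | COc1cc(OC)c(OC)cc1C=O | starting material
2 | diethyl (3-oxobutan-2-yl)phosphonate | CCOP(=O)(OCC)C(C)C(C)=O | starting material
3 | sodium salt of the carbanion of 2 | CCOP(=O)(OCC)[C-](C)C(C)=O.[Na+] | intermediate
4 | (E)-3-methyl-4-(2,4,5-trimethoxyphenyl)but-3-en-2-one | COc1cc(OC)c(OC)cc1/C=C(C)/C(C)=O | intermediate
5 | (E)-1-(2,3-dimethylbuta-1,3-dien-1-yl)-2,4,5-trimethoxybenzene | COc1cc(OC)c(OC)cc1/C=C(C)/C(C)=C | intermediate
6 | ethynyltrimethylsilane | C#C[Si](C)(C)C | starting material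
7 | methyl 2,2-dimethoxypropanoate | COC(=O)C(C)(OC)OC | starting material
8 | lithium (trimethylsilyl)acetylide | [Li+].[C-]#C[Si](C)(C)C | intermediate
9 | 4,4-dimethoxy-1-(trimethylsilyl)pent-1-yn-3-one | CC(OC)(OC)C(=O)C#C[Si](C)(C)C | intermediate
10 | 1-bromo-4,4-dimethoxypent-1-yn-3-one | CC(OC)(OC)C(=O)C#CBr | intermediate
11 | 1-[2-bromo-4,5-dimethyl-6-(2,4,5-trimethoxyphenyl)cyclohexa-1,4-dien-1-yl]-2,2-dimethoxypropan-1-one (racemic) | CC(OC)(OC)C(=O)C1=C(Br)CC(C)=C(C)C1c1cc(OC)c(OC)cc1OC | intermediate
12 | 1-[3-bromo-2',4',5'-trimethoxy-5,6-dimethyl-(1,1'-biphenyl)-2-yl]-2,2-dimethoxypropan-1-one | CC(OC)(OC)C(=O)c1c(Br)cc(C)c(C)c1-c1cc(OC)c(OC)cc1OC | intermediate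
13 | 1-[3-bromo-2',4',5'-trimethoxy-5,6-dimethyl-(1,1'-biphenyl)-2-yl]-2-methoxyprop-2-en-1-one | C=C(OC)C(=O)c1c(Br)cc(C)c(C)c1-c1cc(OC)c(OC)cc1OC | intermediate
14 | 2-methoxy-6,7-dimethyl-8-(2,4,5-trimethoxyphenyl)naphthalene-1,4-dione | COC1=CC(=O)c2cc(C)c(C)c(-c3cc(OC)c(OC)cc3OC)c2C1=O | target

**Step count and risks**

Total step count: 7. Longest linear sequence: 5 steps (steps 1, 2, 5, 6, 7 from 1; equally steps 3, 4, 5, 6, 7 from 7).

Steps most likely to fail:

Step 7. The acyl group may insert in the exo mode and then reach the six-membered ring by acyl migration through a cyclopropanolate, which could exchange which carbonyl neighbours the methoxy carbon. The palladium enolate may also be protonated instead of undergoing β-hydride elimination, which would stall turnover, and the captodative alkene may oligomerise at 100 °C. The fallback sets out from 12 and comes back at 14, and makes the same ring bond with the opposite polarity. 12 would be methoxycarbonylated (Pd(OAc)2, Xantphos, CO 1 atm, MeOH, Et3N, toluene, 80 °C) to methyl 2-(2,2-dimethoxypropanoyl)-2',4',5'-trimethoxy-5,6-dimethyl-(1,1'-biphenyl)-3-carboxylate F1. Aqueous trifluoroacetic acid would unmask the ketal to methyl 2',4',5'-trimethoxy-5,6-dimethyl-2-(2-oxopropanoyl)-(1,1'-biphenyl)-3-carboxylate F2. LiN(SiMe3)2 in THF (−78 → 0 °C) would deprotonate the methyl ketone, and the enolate should close onto the ester in a Dieckmann-type Claisen condensation to give 2-hydroxy-6,7-dimethyl-8-(2,4,5-trimethoxyphenyl)naphthalene-1,4-dione F3. O-Methylation (Me2SO4, K2CO3, acetone) should then give 14.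

Step 5. The bromo ynone may be consumed by conjugate addition or oligomerisation before it cycloadds, and the orientation of the cycloaddition between two hindered termini may be incompletely controlled. The fallback sets out from 5 and comes back at 13; it carries only the ester carbon in a robust dienophile and adds the two-carbon enol ether unit afterwards. 5 would be heated in toluene at 110 °C with methyl 3-bromoprop-2-ynoate F4 (from methyl propiolate, NBS, catalytic AgNO3) to give methyl 2-bromo-4,5-dimethyl-6-(2,4,5-trimethoxyphenyl)cyclohexa-1,4-diene-1-carboxylate F5. DDQ should aromatise this to methyl 3-bromo-2',4',5'-trimethoxy-5,6-dimethyl-(1,1'-biphenyl)-2-carboxylate F6. i-Bu2AlH would reduce the ester to [3-bromo-2',4',5'-trimethoxy-5,6-dimethyl-(1,1'-biphenyl)-2-yl]methanol F7, and MnO2 would give 3-bromo-2',4',5'-trimethoxy-5,6-dimethyl-(1,1'-biphenyl)-2-carbaldehyde F8. 1-Methoxyvinyllithium (methyl vinyl ether, t-BuLi, THF, −78 °C) would add to give 1-[3-bromo-2',4',5'-trimethoxy-5,6-dimethyl-(1,1'-biphenyl)-2-yl]-2-methoxyprop-2-en-1-ol F9, and MnO2 oxidation should return to 13.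

Step 6. Ionisation of a ketal next to a carbonyl group may be slow, and the product enol ether may hydrolyse or oligomerise under the Lewis acid. The fallback sets out from 12 and comes back at 13; it makes the enol ether by O-alkylation instead of elimination. 12 would be hydrolysed with aqueous trifluoroacetic acid to 1-[3-bromo-2',4',5'-trimethoxy-5,6-dimethyl-(1,1'-biphenyl)-2-yl]propane-1,2-dione F10. KN(SiMe3)2 (THF, −78 °C) would form the enolate at the methyl group, the only enolisable position, and MeOTf with DMPU should methylate it on oxygen to give 13.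

**Further compounds**

F1 | step 7 | methyl 2-(2,2-dimethoxypropanoyl)-2',4',5'-trimethoxy-5,6-dimethyl-(1,1'-biphenyl)-3-carboxylate | COC(=O)c1cc(C)c(C)c(-c2cc(OC)c(OC)cc2OC)c1C(=O)C(C)(OC)OC
F2 | step 7 | methyl 2',4',5'-trimethoxy-5,6-dimethyl-2-(2-oxopropanoyl)-(1,1'-biphenyl)-3-carboxylate | COC(=O)c1cc(C)c(C)c(-c2cc(OC)c(OC)cc2OC)c1C(=O)C(C)=O
F3 | step 7 | 2-hydroxy-6,7-dimethyl-8-(2,4,5-trimethoxyphenyl)naphthalene-1,4-dione | OC1=CC(=O)c2cc(C)c(C)c(-c3cc(OC)c(OC)cc3OC)c2C1=O
F4 | step 5 | methyl 3-bromoprop-2-ynoate | COC(=O)C#CBr
F5 | step 5 | methyl 2-bromo-4,5-dimethyl-6-(2,4,5-trimethoxyphenyl)cyclohexa-1,4-diene-1-carboxylate (racemic) | COC(=O)C1=C(Br)CC(C)=C(C)C1c1cc(OC)c(OC)cc1OC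
F6 | step 5 | methyl 3-bromo-2',4',5'-trimethoxy-5,6-dimethyl-(1,1'-biphenyl)-2-carboxylate | COC(=O)c1c(Br)cc(C)c(C)c1-c1cc(OC)c(OC)cc1OC
F7 | step 5 | [3-bromo-2',4',5'-trimethoxy-5,6-dimethyl-(1,1'-biphenyl)-2-yl]methanol | OCc1c(Br)cc(C)c(C)c1-c1cc(OC)c(OC)cc1OC
F8 | step 5 | 3-bromo-2',4',5'-trimethoxy-5,6-dimethyl-(1,1'-biphenyl)-2-carbaldehyde | O=Cc1c(Br)cc(C)c(C)c1-c1cc(OC)c(OC)cc1OC
F9 | step 5 | 1-[3-bromo-2',4',5'-trimethoxy-5,6-dimethyl-(1,1'-biphenyl)-2-yl]-2-methoxyprop-2-en-1-ol (racemic) | C=C(OC)C(O)c1c(Br)cc(C)c(C)c1-c1cc(OC)c(OC)cc1OC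
F10 | step 6 | 1-[3-bromo-2',4',5'-trimethoxy-5,6-dimethyl-(1,1'-biphenyl)-2-yl]propane-1,2-dione | CC(=O)C(=O)c1c(Br)cc(C)c(C)c1-c1cc(OC)c(OC)cc1OC
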